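**Retrosynthetic overview**

1. Both bibenzyl bridges are carried at a higher oxidation level (a stilbene C=C for ring A–ring B, a benzylic lactone C–O for ring C–ring D). One final hydrogenation/hydrogenolysis takes both down and also removes the single benzyl ether.
2. Key disconnection: the ring A–ring B bridge is cut into two aldehydes, 4-(benzyloxy)benzaldehyde and 3-hydroxy-5-methoxybenzaldehyde. The first becomes its N–H hydrazone, a benzyl-carbanion equivalent with reversed polarity at the formyl carbon, which couples to the formyl carbon of the second under [RuCl2(p-cymene)]2 catalysis with loss of N2 and water.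
3. Diaryl ether (ring B–O–ring C): SNAr of the resulting phenol on 4-fluorobenzaldehyde.
4. Ring C–ring D bridge: the new aldehyde takes up the benzylic dianion of methyl 2-hydroxy-4-methoxy-6-methylbenzoate and lactonises.
5. Ring order: rings A, B, C and D are all bought as intact benzene rings. The only ring formed is the lactone (step 3), and it is opened again in step 4.

Assumption: the target SMILES has no stereocentre and no stereogenic double bond, so the compound is achiral and "single enantiomer" asks for nothing. The one stereocentre formed on the way (C3 of the lactone made in step 3) is racemic and is removed in the last step.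

**Route**

Step 1
Reactants: 1 4-(benzyloxy)benzaldehyde; 2 3-hydroxy-5-methoxybenzaldehyde
Product: 4 (E)-3-[4-(benzyloxy)styryl]-5-methoxyphenol, via hydrazone 3 (not isolated)
Conditions: 1, N2H4·H2O (1.1 equiv), THF, rt, 1 h; then 2, [RuCl2(p-cymene)]2 (2.5 mol%), Me2PCH2CH2PMe2 (5 mol%), KOtBu (2.2 equiv), THF, 60 °C, 16 h; 1 M HCl work-up
Reagents that add atoms: none
Why: The N–H hydrazone 3 is a benzyl-carbanion equivalent of aldehyde 1 (carbonyl umpolung of the Wolff–Kishner type) that, on a divalent ruthenium–diphosphine catalyst, adds through carbon to the formyl group of 2 and then loses N2 and hydroxide (E1cB) to give the stilbene, a ruthenium-catalysed hydrazone-mediated carbonyl–carbonyl reductive olefination joining two formyl carbons; the phenol is carried as its potassium salt (hence the extra KOtBu) and the E/Z ratio does not matter because the C=C bond is hydrogenated in step 4.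

Step 2
Reactants: 4 (E)-3-[4-(benzyloxy)styryl]-5-methoxyphenol; 5 4-fluorobenzaldehyde
Product: 6 (E)-4-{3-[4-(benzyloxy)styryl]-5-methoxyphenoxy}benzaldehyde
Conditions: K2CO3 (2 equiv), DMF, 110 °C, 12 h
Reagents that add atoms: none
Why: Nucleophilic aromatic substitution (SNAr): the potassium phenoxide of 4 adds para to the formyl group of 5, which stabilises the Meisenheimer adduct, and fluoride leaves, while the stilbene and the benzyl ether are inert to K2CO3.

Step 3
Reactants: 7 methyl 2-hydroxy-4-methoxy-6-methylbenzoate; 6 (E)-4-{3-[4-(benzyloxy)styryl]-5-methoxyphenoxy}benzaldehyde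
Product: 10 rac-3-(4-{3-[(E)-2-(4-benzyloxyphenyl)ethenyl]-5-methoxyphenoxy}phenyl)-8-hydroxy-6-methoxy-3,4-dihydro-1H-isochromen-1-one, via dilithio dianion 8 (not isolated), via dilithium aldol alkoxide 9 (not isolated)
Conditions: 7 (1.3 equiv), LiN(iPr)2 (2.7 equiv), THF, −78 °C, 1 h; then 6, −78 °C to rt; 1 M HCl work-up
Reagents that add atoms: none
Why: Lateral lithiation of the o-toluate (phenoxide first, then the benzylic CH3, whose anion is delocalised into the ester) gives dianion 8, which adds 1,2 to the aldehyde of 6, and alkoxide 9 closes the six-membered lactone on the neighbouring ester with loss of methoxide (toluate-anion aldol–lactonisation, the classical route to 3-aryl-3,4-dihydroisocoumarins); the new stereocentre C3 is formed racemic and is erased in step 4.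

Step 4
Reactants: 10 rac-3-(4-{3-[(E)-2-(4-benzyloxyphenyl)ethenyl]-5-methoxyphenoxy}phenyl)-8-hydroxy-6-methoxy-3,4-dihydro-1H-isochromen-1-one
Product: 12 target acid 2-hydroxy-6-[2-(4-{3-[2-(4-hydroxyphenyl)ethyl]-5-methoxyphenoxy}phenyl)ethyl]-4-methoxybenzoic acid, via saturated phenolic lactone 11 (not isolated)
Conditions: H2 (4 bar), Pd/C (10% palladium on carbon), EtOAc/AcOH 1:1, 50 °C, 24 h
Reagents that add atoms: none
Why: Heterogeneous hydrogenation–hydrogenolysis over palladium: the C=C bond is saturated and the benzyl aryl ether cleaved first (giving 11), then the lactone C3–O bond, a benzylic ester C–O bond activated by the para aryloxy group, is hydrogenolysed like a benzyl ester, which turns C3 into CH2, frees the carboxylic acid and removes the only stereocentre.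

**Compound list**

1 | 4-(benzyloxy)benzaldehyde | O=Cc1ccc(OCc2ccccc2)cc1 | starting material
2 | 3-hydroxy-5-methoxybenzaldehyde | COc1cc(O)cc(C=O)c1 | starting material
3 | (E)-[4-(benzyloxy)benzylidene]hydrazine (N–H hydrazone of 1) | N/N=C/c1ccc(OCc2ccccc2)cc1 | intermediate (not isolated)
4 | (E)-3-[4-(benzyloxy)styryl]-5-methoxyphenol | COc1cc(O)cc(/C=C/c2ccc(OCc3ccccc3)cc2)c1 | intermediate
5 | 4-fluorobenzaldehyde | O=Cc1ccc(F)cc1 | starting material
6 | (E)-4-{3-[4-(benzyloxy)styryl]-5-methoxyphenoxy}benzaldehyde | COc1cc(Oc2ccc(C=O)cc2)cc(/C=C/c2ccc(OCc3ccccc3)cc2)c1 | intermediate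
7 | methyl 2-hydroxy-4-methoxy-6-methylbenzoate | COC(=O)c1c(C)cc(OC)cc1O | starting material
8 | dilithio dianion of 7 (lithium phenoxide, benzylic carbanion) | [Li+].[Li+].[CH2-]c1cc(OC)cc([O-])c1C(=O)OC | intermediate (not isolated)
9 | dilithium salt of methyl 2-hydroxy-6-[2-hydroxy-2-(4-{3-[(E)-2-(4-benzyloxyphenyl)ethenyl]-5-methoxyphenoxy}phenyl)ethyl]-4-methoxybenzoate (racemic) | [Li+].[Li+].COC(=O)c1c([O-])cc(OC)cc1CC([O-])c1ccc(Oc2cc(OC)cc(/C=C/c3ccc(OCc4ccccc4)cc3)c2)cc1 | intermediate (not isolated)
10 | rac-3-(4-{3-[(E)-2-(4-benzyloxyphenyl)ethenyl]-5-methoxyphenoxy}phenyl)-8-hydroxy-6-methoxy-3,4-dihydro-1H-isochromen-1-one | COc1cc(O)c2C(=O)OC(Cc2c1)c1ccc(Oc2cc(OC)cc(/C=C/c3ccc(OCc4ccccc4)cc3)c2)cc1 | intermediate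
11 | rac-8-hydroxy-3-(4-{3-[2-(4-hydroxyphenyl)ethyl]-5-methoxyphenoxy}phenyl)-6-methoxy-3,4-dihydro-1H-isochromen-1-one | COc1cc(O)c2C(=O)OC(Cc2c1)c1ccc(Oc2cc(OC)cc(CCc3ccc(O)cc3)c2)cc1 | intermediate (not isolated)
12 | 2-hydroxy-6-[2-(4-{3-[2-(4-hydroxyphenyl)ethyl]-5-methoxyphenoxy}phenyl)ethyl]-4-methoxybenzoic acid (achiral) | COc1cc(CCc2ccc(O)cc2)cc(Oc2ccc(CCc3cc(OC)cc(O)c3C(=O)O)cc2)c1 | target

**Step count and risks**

Total step count: 4. Longest linear sequence: 4 (1 + 2 → 4 → 6 → 10 → 12).

The three steps most likely to fail: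

Step 1. The hydrazone coupling is run on a free phenol, which consumes base and gives a poorly soluble phenoxide. Azine formation between 3 and 2, and Wolff–Kishner reduction of 3, compete. The fallback replaces the catalytic coupling by a stoichiometric acyl-anion alkylation (Corey–Seebach); it sets out from 2 and comes back to the route at 11. Aldehyde 2 and propane-1,3-dithiol (BF3·OEt2, CH2Cl2, 0 °C to rt) give 3-(1,3-dithian-2-yl)-5-methoxyphenol F1. Double deprotonation (n-BuLi, 2.2 equiv, THF, −30 °C) and C-alkylation with 4-(benzyloxy)benzyl chloride give 3-{2-[4-(benzyloxy)benzyl]-1,3-dithian-2-yl}-5-methoxyphenol F2. Ni2B made in the flask from NiCl2·6H2O and NaBH4 (MeOH/THF, 0 °C) removes the sulfur and leaves 3-{2-[4-(benzyloxy)phenyl]ethyl}-5-methoxyphenol F3, the dihydro form of 4. F3 is then taken through the conditions of steps 2 and 3 with 5 and 7. This gives 4-(3-{2-[4-(benzyloxy)phenyl]ethyl}-5-methoxyphenoxy)benzaldehyde F4 and then rac-3-(4-{3-[2-(4-benzyloxyphenyl)ethyl]-5-methoxyphenoxy}phenyl)-8-hydroxy-6-methoxy-3,4-dihydro-1H-isochromen-1-one F5. Under the conditions of step 4, F5 loses its benzyl group to give 11 and goes on to 12.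

Step 3. The unprotected dianion 8 may form incompletely or self-condense, and the phenoxide-deactivated ester may lactonise slowly. The fallback uses a protected, singly deprotonated nucleophile with a built-in activated acyl group; it sets out from 7 and comes back at 10. Saponification of 7 (KOH, DMSO/H2O, 60 °C; cold acidification to avoid decarboxylation) gives 2-hydroxy-4-methoxy-6-methylbenzoic acid F6. Acetone, (CF3CO)2O and CF3CO2H (0 °C to rt) close it to 7-methoxy-2,2,5-trimethyl-4H-1,3-benzodioxin-4-one F7. One equivalent of LiN(iPr)2 (THF, −78 °C) deprotonates the benzylic methyl group, and 6 is added. The resulting alkoxide attacks the dioxinone carbonyl, acetone is expelled, and 10 is obtained directly after work-up.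

Step 4. Hydrogenolysis of the lactone C3–O bond may stall at 11 after the alkene and benzyl ether have reacted. The fallback opens the lactone by elimination before any hydrogenation; it sets out from 10 and comes back at 12. KOtBu (3 equiv, DMSO, rt to 50 °C) removes a benzylic C4 proton, and the carboxylate leaves from C3 (E1cB-type β-elimination). This gives 6-{(E)-2-[4-(3-{(E)-2-[4-(benzyloxy)phenyl]ethenyl}-5-methoxyphenoxy)phenyl]ethenyl}-2-hydroxy-4-methoxybenzoic acid F8. Ordinary hydrogenation (H2 1 atm, Pd/C, EtOAc/EtOH, rt) then saturates both C=C bonds and removes the benzyl group to give 12.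

**Further compounds**

F1 | step 1 | 3-(1,3-dithian-2-yl)-5-methoxyphenol | COc1cc(O)cc(C2SCCCS2)c1
F2 | step 1 | 3-{2-[4-(benzyloxy)benzyl]-1,3-dithian-2-yl}-5-methoxyphenol | COc1cc(O)cc(C2(Cc3ccc(OCc4ccccc4)cc3)SCCCS2)c1
F3 | step 1 | 3-{2-[4-(benzyloxy)phenyl]ethyl}-5-methoxyphenol | COc1cc(O)cc(CCc2ccc(OCc3ccccc3)cc2)c1
F4 | step 1 | 4-(3-{2-[4-(benzyloxy)phenyl]ethyl}-5-methoxyphenoxy)benzaldehyde | COc1cc(Oc2ccc(C=O)cc2)cc(CCc2ccc(OCc3ccccc3)cc2)c1
F5 | step 1 | rac-3-(4-{3-[2-(4-benzyloxyphenyl)ethyl]-5-methoxyphenoxy}phenyl)-8-hydroxy-6-methoxy-3,4-dihydro-1H-isochromen-1-one | COc1cc(O)c2C(=O)OC(Cc2c1)c1ccc(Oc2cc(OC)cc(CCc3ccc(OCc4ccccc4)cc3)c2)cc1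
F6 | step 3 | 2-hydroxy-4-methoxy-6-methylbenzoic acid | COc1cc(C)c(C(=O)O)c(O)c1
F7 | step 3 | 7-methoxy-2,2,5-trimethyl-4H-1,3-benzodioxin-4-one | COc1cc(C)c2C(=O)OC(C)(C)Oc2c1
F8 | step 4 | 6-{(E)-2-[4-(3-{(E)-2-[4-(benzyloxy)phenyl]ethenyl}-5-methoxyphenoxy)phenyl]ethenyl}-2-hydroxy-4-methoxybenzoic acid | COc1cc(O)c(C(=O)O)c(/C=C/c2ccc(Oc3cc(OC)cc(/C=C/c4ccc(OCc5ccccc5)cc4)c3)cc2)c1
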